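## Structural features

The target is a 5,6,7,8-tetrahydroquinoline: a pyridine ring (N1, C2–C4, C4a, C8a) fused through C4a–C8a to a saturated six-membered carbocycle (C5–C8). C6 is an all-carbon quaternary centre carrying a 3,4-dimethoxyphenyl ring, a CH2CH2N(CH3)C(O)CH3 chain and the ring methylenes C5 and C7. It is the only stereocentre and is R (priorities aryl > CH2CH2N > C5 > C7). No stereocentre stands next to it, and the two ring arms differ only in how they reach the pyridine (C5 is bonded to C4a, C7 reaches C8a through C8). The groups are robust but not inert: the pyridine nitrogen is basic, nucleophilic and binds metals; the dimethoxyphenyl ring makes any styrene-type precursor acid-sensitive; the tertiary amide is stable. The real difficulty is the enantioselective construction of C6 together with the carbocycle. The key step uses the fact that the side-chain nitrogen lies three atoms from C5 along N–CH2–CH2–C6–C5, so an N–C5 bond closes a pyrrolidine (N, C5, C6 and the two chain carbons). Because C5 is benzylic to the pyridine, this bond can later be cut by hydrogenolysis; while it exists, C6 has a neighbouring stereocentre and a chiral nitrogen substituent to control it.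

## Logic of the disconnections

18 to 16 (through 17): the N–CH3 bond of the tertiary amide is cut. The methyl group is the one part of the side chain that the cycloaddition cannot supply, and taking it off an amide avoids a separate mono-methylation of a primary amine. The gain is a secondary amide that needs no protecting group. The forward step must alkylate the amide anion faster than the pyridine nitrogen.

16 to 15: the N–C(O) bond to the acetyl group is cut. This exposes a primary amine; the forward step only needs chemoselective N-acylation.

15 to 14: read backwards, a bond is added from the side-chain nitrogen to C5 and a 1-phenylethyl group is placed on nitrogen; forwards, these two benzylic C–N bonds are cut. This turns an isolated quaternary centre into one corner of a cis-fused pyrrolidine and creates the retron for a dipolar cycloaddition. The forward step must cleave both C–N bonds and leave the pyridine ring, the aryl ethers and C6 untouched; C5 returns to CH2, so its configuration no longer matters.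

14 to 8 and 12 (through 13): three bonds are cut, C5–C6, the bond between the two side-chain carbons, and C5–N. This is the strategic cut: two rings, the quaternary carbon and both stereocentres disappear, leaving 8, which is achiral, and 12, which carries the only chiral information. The forward step must add 13 intramolecularly in the fused sense, with cis fusion, on the alkene face that gives 6R; face selection is the weak point and a separation of diastereomers is planned.

8 to 6 and 7: the bond between the dimethoxyphenyl ring and the alkene carbon is cut. Making this bond last on this branch means the acid-sensitive electron-rich styrene is formed only after the acetal is gone, and no 2-arylallyl halide is needed. The forward cross-coupling must tolerate a free aldehyde and a pyridine.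

6 to 5: the aldehyde is masked (two acetal C–O bonds, read backwards). The mask is needed for the carbanion chemistry; its removal must spare the vinyl bromide.

5 to 2 and 3 (through 4): the CH2–CH2 bond next to the pyridine (the future C7–C8 bond) is cut. The 2-methyl group is acidic enough for lateral lithiation, and 3 offers an allylic bromide for substitution while keeping a vinylic bromide for the later coupling. The forward step must deprotonate only the methyl group and substitute only at the allylic carbon.

2 to 1: the acetal C–O bonds are cut, leading to a commercial aldehyde.

12 to 11, then 11 to 9 and 10: the ester C–O bond, then the N–CH2 bond. The forward steps must stop at monoalkylation and must not touch the benzylic stereocentre.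

## Other disconnections considered

Alternative 1: The cut is the aryl–alkyl bond C4a–C5, with C8 raised to a ketone so that C5–C8 come from a four-membered ring. The key step would deliver the 8-oxo compound A1 (tert-butyl N-{2-[6-(3,4-dimethoxyphenyl)-8-oxo-5,6,7,8-tetrahydroquinolin-6-yl]ethyl}-N-methylcarbamate) from the achiral cyclobutanol A2. In A2 the carbinol carbon (future C8) bears the 3-bromopyridin-2-yl group and the opposite ring carbon (future C6) bears the aryl ring and the protected chain. With Pd(OAc)2, a chiral ferrocenyl P,N ligand and Cs2CO3, zerovalent palladium would insert into the C4a–Br bond. The palladium alkoxide would then break one of the two enantiotopic ring bonds at the carbinol carbon by β-carbon elimination, and reductive elimination would join the released CH2 to C4a.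
- In favour: C6 is set by a catalyst, ring strain drives the C–C cleavage, no diastereomers need separating, and the chain arrives with its N-methyl group, so no late N-methylation is needed. On these points it is better than the chosen plan.
- Against: the established scope of this palladium chemistry is mainly intermolecular arylation. The ring-forming variant on a 2-pyridyl carbinol needs β-carbon elimination from a small palladium alkoxide chelate beside a coordinating pyridine nitrogen, and its selectivity cannot be assumed.
- Against: A2 exists as cis and trans isomers that would be expected to give opposite configurations at C6. Addition of a 3-bromo-2-pyridyl organometallic to the cyclobutanone A3 would hardly distinguish an aryl group from a CH2CH2N chain.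
- Against: A3 itself needs a multi-step synthesis that installs the aryl-bearing quaternary carbon. After the key step the C8 ketone must be removed (two steps) and the carbamate exchanged for acetyl.
- Comparison: both plans create C6 and the carbocycle in one step. The alternative has the better source of asymmetry but rests on an untested substrate class, whereas the ylide cycloaddition is a known type. It is longer (about eleven to twelve steps against ten).

Alternative 2: The cut is the bond from C6 to the first side-chain carbon, made by C–H insertion while C5 is temporarily oxygenated. The key step would give the cis-fused γ-lactone A4 from the trans diazoacetate A5 (ester oxygen on C5 and hydrogen on C6 cis). Rh2(cap)4 (dirhodium tetracaprolactamate, a divalent rhodium dimer) would form the carbenoid, which inserts into the tertiary benzylic C6–H bond with retention. Hydrogenolysis of the benzylic C5–O bond, amide formation with methylamine, reduction and acetylation would finish.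
- In favour: five-membered insertion into an electron-rich tertiary benzylic C–H bond is the preferred mode. Transfer of configuration is strict, so the key step itself carries no stereochemical uncertainty; on this it is better than the chosen plan. The lactone carbonyl is the future N–CH2 carbon, and methylamine brings the N-methyl group.
- Against: the absolute configuration and the trans relationship must already be present in A5, which needs a separate asymmetric step. The pyridine nitrogen can occupy the axial sites of the dirhodium catalyst or capture the carbenoid as an ylide. The dimethoxyphenyl ring invites addition to the arene, and a diazo compound must be made and handled.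
- Comparison: both plans use a temporary bond at C5 (C5–O there, C5–N here) that is removed by benzylic hydrogenolysis, so that liability is equal. Step count is about equal (nine to ten). The alternative forms one skeletal bond and one ring in its key step against three bonds and two rings, and does not build the carbocycle.

Alternative 3: The cut is the C7=C8 bond of a 5,6-dihydroquinoline, with the side chain carried as a vinyl group. The key step would give the diene A6 (6-(3,4-dimethoxyphenyl)-6-vinyl-5,6-dihydroquinoline) from the achiral triene A7, whose C6 carries two enantiotopic vinyl groups. The chiral alkylidene Mo(N-2,6-iPr2C6H3)(CHCMe2Ph) with a chiral biphenolate would join the 2-vinylpyridine terminus to one of them with loss of ethylene. Hydroboration–oxidation of the remaining vinyl group, replacement of the hydroxyl by methylamine, acetylation and hydrogenation of C7=C8 would follow.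
- In favour: catalytic desymmetrisation sets C6 without auxiliary or separation, which is better than the chosen plan. The remaining vinyl group has exactly the two side-chain carbons. In closing the carbocycle in the key step the two plans are equal.
- Against: the hexavalent molybdenum centre is Lewis acidic and would be expected to be inhibited by the pyridine nitrogen beside the reacting vinyl group. A 2-vinylpyridine is a reluctant metathesis partner and the vinyl groups on the quaternary carbon are hindered.
- Against: A7 needs a gem-divinyl, aryl-substituted quaternary carbon, which costs several steps. After ring closure the terminal vinyl group must be functionalised beside the C7=C8 bond and a borane-binding pyridine.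
- Comparison: it is the more elegant source of asymmetry, but catalyst compatibility with this heteroarene is doubtful, whereas the thermal cycloaddition needs no metal. It forms one bond and one ring against three bonds and two rings, and is clearly longer (about thirteen steps).

Key step: step 7

## Remarks before the steps

- The stereodescriptors of 14 were re-derived. Compound 14 as drawn is cis-fused (5S,6R), and its C6 has the same spatial arrangement as C6 (R) of 18. No structure needed correction.
- Assumption: the sense and size of the facial induction by the 1-phenylethyl group cannot be predicted with confidence. The route assumes the two cis-fused diastereomers formed in step 7 are separable and that the (5S,6R) isomer is taken on.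
- Design changes on the way to the precursor: the aryl ring is introduced by cross-coupling after the acetal has been removed, so the electron-rich styrene never meets aqueous acid. The allylic electrophile is commercial 2,3-dibromopropene, which removes the need for a 2-arylallyl bromide.
- Numbered reactants are not repeated on the "Reagents that add atoms" line.

## Route

Step 1
Reactants: 1 2-methylnicotinaldehyde
Product: 2 3-(1,3-dioxolan-2-yl)-2-methylpyridine
Conditions: HOCH2CH2OH (3 equiv), p-TsOH·H2O (1.1 equiv), toluene, reflux, water separator; aq NaHCO3
Reagents that add atoms: ethylene glycol, OCCO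
Why: Acid-catalysed acetalisation driven by azeotropic removal of water; slightly more than one equivalent of acid is used because the pyridine nitrogen takes up the first. The cyclic acetal protects the aldehyde from the base and carbanion of step 2.

Step 2
Reactants: 2 3-(1,3-dioxolan-2-yl)-2-methylpyridine; 3 2,3-dibromopropene
Product: 5 2-(3-bromobut-3-en-1-yl)-3-(1,3-dioxolan-2-yl)pyridine, via picolyllithium 4 (not isolated)
Conditions: LiN(iPr)2 (commercial solution, 1.05 equiv), THF, −78 °C; 3 (1.2 equiv), −78 to −20 °C
Reagents that add atoms: none
Why: Lateral lithiation of the 2-methyl group of a pyridine, then substitution at the allylic C–Br bond of 3; direct and allylic-transposition attack give the same product and the vinylic bromide is inert. No stereocentre is formed.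

Step 3
Reactants: 5 2-(3-bromobut-3-en-1-yl)-3-(1,3-dioxolan-2-yl)pyridine
Product: 6 2-(3-bromobut-3-en-1-yl)nicotinaldehyde
Conditions: 2 M HCl, THF, 60 °C; then NaHCO3
Reagents that add atoms: water, O
Why: Aqueous acid hydrolysis of the acetal; a vinyl bromide is stable to dilute acid, which is why deprotection is placed before the electron-rich aryl group is introduced.

Step 4
Reactants: 6 2-(3-bromobut-3-en-1-yl)nicotinaldehyde; 7 3,4-dimethoxyphenylboronic acid
Product: 8 2-[3-(3,4-dimethoxyphenyl)but-3-en-1-yl]nicotinaldehyde
Conditions: Pd(PPh3)4 (5 mol %), K2CO3 (2.5 equiv), 1,4-dioxane/H2O, 85 °C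
Reagents that add atoms: none
Why: Suzuki–Miyaura coupling of a 1,1-disubstituted vinyl bromide with an electron-rich arylboronic acid (oxidative addition of zerovalent palladium, transmetallation, reductive elimination). The non-enolisable aldehyde and the pyridine are tolerated under carbonate conditions.

Step 5
Reactants: 9 1-phenylethylamine; 10 tert-butyl bromoacetate
Product: 11 tert-butyl N-(1-phenylethyl)glycinate
Conditions: 9 (1.2 equiv), K2CO3 (1.5 equiv), MeCN, 0 °C to rt
Reagents that add atoms: none
Why: SN2 N-alkylation of a primary amine with an α-bromo ester; α-branching of the amine and its slight excess limit dialkylation. The benzylic stereocentre is not involved.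

Step 6
Reactants: 11 tert-butyl N-(1-phenylethyl)glycinate
Product: 12 N-(1-phenylethyl)glycine
Conditions: CF3CO2H, CH2Cl2, rt; evaporate; Dowex 50W (H+ form), elute aq NH3
Reagents that add atoms: none
Why: Acidolysis of the tert-butyl ester with loss of 2-methylpropene; ion exchange gives the free zwitterionic amino acid needed for decarboxylative ylide formation. The stereocentre is untouched.

Step 7
Reactants: 8 2-[3-(3,4-dimethoxyphenyl)but-3-en-1-yl]nicotinaldehyde; 12 N-(1-phenylethyl)glycine, whichever enantiomer favours the (5S,6R) cycloadduct
Product: 14 (5S,6R)-cis-fused N-(1-phenylethyl)pyrrolidine cycloadduct [(3aR,9bS)-3a-(3,4-dimethoxyphenyl)-1-(1-phenylethyl)-2,3,3a,4,5,9b-hexahydro-1H-pyrrolo[2,3-f]quinoline], via azomethine ylide 13 (not isolated)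
Conditions: 12 (2 equiv), toluene, 110 °C, water separator; 8 added over 6 h (final 0.02 M); chromatographic separation of diastereomers
Reagents that add atoms: none
Why: Condensation of the secondary amine of 12 with the aldehyde of 8, followed by loss of water and CO2, generates the non-stabilised azomethine ylide 13, whose carbanionic terminus C5 is conjugated with the pyridine and whose other terminus is the glycine CH2. 13 adds across the tethered alkene in a concerted suprafacial [3+2] process; the closest known reaction type is the decarboxylative azomethine ylide cycloaddition of ortho-alkenyl aryl aldehydes with N-alkylglycines onto unactivated styrene-type alkenes. The six-membered carbocycle closes in the fused mode by C5–C6 bond formation (a 6-exo attack on the internal alkene carbon; the four-atom link C4a–C8a–C8–C7 disfavours the bridged regiochemistry, which would need a seven-membered ring). The pyrrolidine closes as the cycloaddition ring itself, from the dipole atoms C5–N–CH2 and the two alkene carbons, through the C5–C6 and CH2–CH2 bonds. C6 is set by the alkene face that meets the dipole, which is controlled by the 1-phenylethyl group on nitrogen; it should hold its hydrogen in the ylide plane and cover one face with the phenyl ring. C5 is set relative to C6 by the tether, since only the cis ring fusion (C5–H and C6–aryl on the same side) is reachable without strain in the transition state. The step needs intramolecular addition to win over capture of 13 by a second molecule of 8 (secured by slow addition and dilution) and fused regiochemistry (secured by the tether); facial selectivity is the least secure requirement because the inducing centre is exocyclic, so the two cis-fused diastereomers are separated here and only the (5S,6R) isomer 14 is carried on.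

Step 8
Reactants: 14 (5S,6R)-cis-fused N-(1-phenylethyl)pyrrolidine cycloadduct
Product: 15 2-[(6R)-6-(3,4-dimethoxyphenyl)-5,6,7,8-tetrahydroquinolin-6-yl]ethan-1-amine
Conditions: H2 (5 bar), Pd(OH)2 on carbon (20 wt %), EtOH/AcOH, 50 °C
Reagents that add atoms: none
Why: Catalytic hydrogenolysis of two benzylic C–N bonds (N-debenzylation type): the auxiliary leaves as ethylbenzene and the ring bond C5–N, benzylic to the pyridine, is cut so that C5 returns to CH2. C6 bears no hydrogen or heteroatom and keeps its configuration; acetic acid keeps the amines protonated so they do not poison the catalyst.

Step 9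
Reactants: 15 2-[(6R)-6-(3,4-dimethoxyphenyl)-5,6,7,8-tetrahydroquinolin-6-yl]ethan-1-amine
Product: 16 N-{2-[(6R)-6-(3,4-dimethoxyphenyl)-5,6,7,8-tetrahydroquinolin-6-yl]ethyl}acetamide
Conditions: Ac2O (1.1 equiv), Et3N, CH2Cl2, 0 °C to rt
Reagents that add atoms: acetic anhydride, CC(=O)OC(C)=O
Why: N-acylation of a primary amine; any acylation at the pyridine nitrogen is reversible and is lost on aqueous work-up.

Step 10
Reactants: 16 N-{2-[(6R)-6-(3,4-dimethoxyphenyl)-5,6,7,8-tetrahydroquinolin-6-yl]ethyl}acetamide
Product: 18 N-{2-[(6R)-6-(3,4-dimethoxyphenyl)-5,6,7,8-tetrahydroquinolin-6-yl]ethyl}-N-methylacetamide (CNP0293830.1), via sodium amidate 17 (not isolated)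
Conditions: NaH (1.2 equiv), THF/DMF, 0 °C; CH3I (1.05 equiv), 0 °C to rt
Reagents that add atoms: iodomethane, CI
Why: Deprotonation of the secondary amide and SN2 N-methylation of the amidate. The anion is far more nucleophilic than the neutral, 2-alkyl-flanked pyridine nitrogen, so one equivalent of CH3I at 0 °C should be consumed before quaternisation competes.

## Compound list

1 | 2-methylnicotinaldehyde (2-methylpyridine-3-carbaldehyde) | Cc1ncccc1C=O | starting material
2 | 3-(1,3-dioxolan-2-yl)-2-methylpyridine | Cc1ncccc1C1OCCO1 | intermediate
3 | 2,3-dibromopropene | C=C(Br)CBr | starting material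
4 | {[3-(1,3-dioxolan-2-yl)pyridin-2-yl]methyl}lithium (picolyllithium) | [Li]Cc1ncccc1C1OCCO1 | intermediate (not isolated)
5 | 2-(3-bromobut-3-en-1-yl)-3-(1,3-dioxolan-2-yl)pyridine | C=C(Br)CCc1ncccc1C1OCCO1 | intermediate
6 | 2-(3-bromobut-3-en-1-yl)nicotinaldehyde | C=C(Br)CCc1ncccc1C=O | intermediate
7 | 3,4-dimethoxyphenylboronic acid | COc1ccc(B(O)O)cc1OC | starting material
8 | 2-[3-(3,4-dimethoxyphenyl)but-3-en-1-yl]nicotinaldehyde | COc1ccc(C(=C)CCc2ncccc2C=O)cc1OC | intermediate
9 | 1-phenylethylamine (one enantiomer; the auxiliary is drawn without its configuration here and in 11–14) | CC(N)c1ccccc1 | starting material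
10 | tert-butyl bromoacetate | CC(C)(C)OC(=O)CBr | starting material
11 | tert-butyl N-(1-phenylethyl)glycinate | CC(NCC(=O)OC(C)(C)C)c1ccccc1 | intermediate
12 | N-(1-phenylethyl)glycine | CC(NCC(=O)O)c1ccccc1 | intermediate
13 | azomethine ylide from 8 and decarboxylated 12: pyridyl–CH(−)–N(+)(=CH2)–CH(CH3)Ph | COc1ccc(C(=C)CCc2ncccc2[CH-][N+](=C)C(C)c2ccccc2)cc1OC | intermediate (not isolated)
14 | (3aR,9bS)-3a-(3,4-dimethoxyphenyl)-1-(1-phenylethyl)-2,3,3a,4,5,9b-hexahydro-1H-pyrrolo[2,3-f]quinoline; in tetrahydroquinoline numbering (5S,6R), pyrrolidine N on C5, CH2CH2 arm on C6, C5–H and C6–aryl cis | COc1ccc([C@]23CCc4ncccc4[C@H]2N(C(C)c2ccccc2)CC3)cc1OC | intermediate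
15 | 2-[(6R)-6-(3,4-dimethoxyphenyl)-5,6,7,8-tetrahydroquinolin-6-yl]ethan-1-amine | COc1ccc([C@]2(CCN)CCc3ncccc3C2)cc1OC | intermediate
16 | N-{2-[(6R)-6-(3,4-dimethoxyphenyl)-5,6,7,8-tetrahydroquinolin-6-yl]ethyl}acetamide | COc1ccc([C@]2(CCNC(C)=O)CCc3ncccc3C2)cc1OC | intermediate
17 | sodium salt of 16 (sodium amidate) | COc1ccc([C@]2(CC[N-]C(C)=O)CCc3ncccc3C2)cc1OC.[Na+] | intermediate (not isolated)
18 | N-{2-[(6R)-6-(3,4-dimethoxyphenyl)-5,6,7,8-tetrahydroquinolin-6-yl]ethyl}-N-methylacetamide | COc1ccc([C@]2(CCN(C)C(C)=O)CCc3ncccc3C2)cc1OC | target

## Step count and least certain steps

Total step count: 10. Longest linear sequence: 8 (steps 1, 2, 3, 4, 7, 8, 9, 10); steps 5 and 6 form the two-step side branch to 12.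

**Step 7 (key step).** The most likely failure is poor facial selectivity. The controlling centre is exocyclic, can rotate about its N–C bond, and lies one atom from the dipole, so the two cis-fused diastereomers may form in similar amounts. A second risk is slow addition to the hindered 1,1-disubstituted alkene, which gives the ylide time to be captured by unreacted aldehyde. Fallback (from 8, back at 15): stereochemistry is obtained by resolution instead of auxiliary control. 8 is heated with commercial N-benzylglycine under the same conditions to give the racemic cis-fused N-benzyl cycloadduct F1. Hydrogenolysis (H2, Pd(OH)2 on carbon, EtOH/AcOH) cuts both benzylic C–N bonds to give the racemic primary amine F2. F2 is resolved by preparative chromatography on a chiral stationary phase, and its (R)-enantiomer is 15.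

**Step 8.** The most likely failure is incomplete cleavage of the ring C5–N bond. After loss of the auxiliary, the secondary amine binds the catalyst, and the benzylic carbon is neopentyl-like and attached to an electron-poor pyridine. Forcing conditions risk reduction of the pyridine ring. Fallback (from 14, back at 18): the hydrogenolysis is staged and the methyl group is introduced early. Mild hydrogenolysis (H2 1 bar, Pd on carbon, MeOH, rt) removes only the auxiliary to give the cis-fused secondary pyrrolidine F3; this is also the material expected if step 8 stalls. Eschweiler–Clarke methylation (aq CH2O, HCO2H, 80 °C) gives the N-methylpyrrolidine F4. The ring C5–N bond is then cut at the tertiary-amine stage (H2, Pd(OH)2 on carbon, EtOH/AcOH), where benzylic C–N hydrogenolysis is generally easier, to give the N-methylamine F5. Acetylation (Ac2O, Et3N) gives 18, and steps 9 and 10 are not needed.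

**Step 10.** The most likely failure is competing methylation of the pyridine nitrogen, or incomplete deprotonation leaving a mixture that is hard to separate from a pyridinium salt. Fallback (from 15, back at 18): no electrophilic methylating agent is used. 15 is heated in ethyl formate to give the formamide F6. LiAlH4 in THF at reflux reduces it to the N-methylamine F5, and acetylation (Ac2O, Et3N) gives 18.

**Step 2.** The most likely failure is loss of the picolyl anion by proton transfer to 2,3-dibromopropene with dehydrobromination of the electrophile, or a second alkylation of the product. Fallback (from 2, back at 8): the aryl group is placed on the electrophile first. Suzuki–Miyaura coupling of commercial 2-bromoprop-2-en-1-ol with 7 (Pd(PPh3)4, K2CO3, dioxane/H2O) gives 2-(3,4-dimethoxyphenyl)prop-2-en-1-ol F7. Appel bromination (CBr4, PPh3, CH2Cl2, 0 °C) gives the allylic bromide F8. Alkylation of 4 (generated from 2 as in step 2) with F8 gives the aryl-alkene acetal F9. Mild hydrolysis (1 M HCl, THF, rt, monitored) gives 8; the cost is that the electron-rich styrene must then survive the acid.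

## Further compounds

F1 | step 7 | rac-(3aR*,9bS*)-1-benzyl-3a-(3,4-dimethoxyphenyl)-2,3,3a,4,5,9b-hexahydro-1H-pyrrolo[2,3-f]quinoline (racemate, cis-fused; one enantiomer drawn) | COc1ccc([C@]23CCc4ncccc4[C@H]2N(Cc2ccccc2)CC3)cc1OC
F2 | step 7 | racemic 2-[6-(3,4-dimethoxyphenyl)-5,6,7,8-tetrahydroquinolin-6-yl]ethan-1-amine | COc1ccc(C2(CCN)CCc3ncccc3C2)cc1OC
F3 | step 8 | (3aR,9bS)-3a-(3,4-dimethoxyphenyl)-2,3,3a,4,5,9b-hexahydro-1H-pyrrolo[2,3-f]quinoline | COc1ccc([C@]23CCc4ncccc4[C@H]2NCC3)cc1OC
F4 | step 8 | (3aR,9bS)-3a-(3,4-dimethoxyphenyl)-1-methyl-2,3,3a,4,5,9b-hexahydro-1H-pyrrolo[2,3-f]quinoline | COc1ccc([C@]23CCc4ncccc4[C@H]2N(C)CC3)cc1OC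
F5 | step 8 | 2-[(6R)-6-(3,4-dimethoxyphenyl)-5,6,7,8-tetrahydroquinolin-6-yl]-N-methylethan-1-amine | COc1ccc([C@]2(CCNC)CCc3ncccc3C2)cc1OC
F6 | step 10 | N-{2-[(6R)-6-(3,4-dimethoxyphenyl)-5,6,7,8-tetrahydroquinolin-6-yl]ethyl}formamide | COc1ccc([C@]2(CCNC=O)CCc3ncccc3C2)cc1OC
F7 | step 2 | 2-(3,4-dimethoxyphenyl)prop-2-en-1-ol | COc1ccc(C(=C)CO)cc1OC
F8 | step 2 | 4-(3-bromoprop-1-en-2-yl)-1,2-dimethoxybenzene | COc1ccc(C(=C)CBr)cc1OC
F9 | step 2 | 2-[3-(3,4-dimethoxyphenyl)but-3-en-1-yl]-3-(1,3-dioxolan-2-yl)pyridine | COc1ccc(C(=C)CCc2ncccc2C2OCCO2)cc1OC
A1 | alternative 1 | tert-butyl N-{2-[6-(3,4-dimethoxyphenyl)-8-oxo-5,6,7,8-tetrahydroquinolin-6-yl]ethyl}-N-methylcarbamate, C6 arranged as in the target | COc1ccc([C@]2(CCN(C)C(=O)OC(C)(C)C)CC(=O)c3ncccc3C2)cc1OC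
A2 | alternative 1 | tert-butyl N-{2-[3-(3-bromopyridin-2-yl)-1-(3,4-dimethoxyphenyl)-3-hydroxycyclobutyl]ethyl}-N-methylcarbamate (achiral; a single cis or trans isomer is required) | COc1ccc(C2(CCN(C)C(=O)OC(C)(C)C)CC(O)(c3ncccc3Br)C2)cc1OC
A3 | alternative 1 | tert-butyl N-{2-[1-(3,4-dimethoxyphenyl)-3-oxocyclobutyl]ethyl}-N-methylcarbamate | COc1ccc(C2(CCN(C)C(=O)OC(C)(C)C)CC(=O)C2)cc1OC
A4 | alternative 2 | cis-fused γ-lactone of 5-hydroxy-6-(3,4-dimethoxyphenyl)-5,6,7,8-tetrahydroquinoline-6-acetic acid, C6 arranged as in the target | COc1ccc([C@]23CCc4ncccc4[C@H]2OC(=O)C3)cc1OC
A5 | alternative 2 | trans-6-(3,4-dimethoxyphenyl)-5,6,7,8-tetrahydroquinolin-5-yl diazoacetate (C5–O and C6–H cis) | COc1ccc([C@@H]2CCc3ncccc3[C@H]2OC(=O)C=[N+]=[N-])cc1OC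
A6 | alternative 3 | 6-(3,4-dimethoxyphenyl)-6-vinyl-5,6-dihydroquinoline, C6 arranged as in the target | COc1ccc([C@]2(C=C)C=Cc3ncccc3C2)cc1OC
A7 | alternative 3 | 3-[2-(3,4-dimethoxyphenyl)-2-vinylbut-3-en-1-yl]-2-vinylpyridine | C=Cc1ncccc1CC(C=C)(C=C)c1ccc(OC)c(OC)c1
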